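**Retrosynthetic overview**
- Terpenoid numbering: ring A = C1–C5 + C10 (gem-dimethyl at C4), ring B = C5–C10, C11 = benzylic CH2. The strategy rests on quaternary C9 and its neighbour C10 being the β- and α-carbons of a C5 ketone in ring B.
- Key disconnection: C9–C11 and C10–C1 in one operation. A benzylcopper reagent from Grignard reagent 12 adds to (S)-3,4-dimethylcyclohex-2-enone 7, and the C5–C10 enolate is captured by α-silyl vinyl ketone 13.
- Ring order: ring B first (aldol condensation, step 2; C9 methyl by cuprate addition and dehydrosilylation, steps 3–4), ring A second (aldol condensation of the 1,5-diketone, step 9).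
- End game: deconjugative gem-dimethylation at C4 puts the alkene at C5=C6, the C3 carbonyl is removed, the tetramethoxyarene is oxidised to the quinone and one methoxy group is hydrolysed.

Key step: step 8

Remark: 3-(trimethylsilyl)but-3-en-2-one 13 and 1,2,4,5-tetramethoxybenzene 8 are taken as purchasable; where a name and a SMILES string differ, the SMILES string holds.

Step 1
Reactants: 1 propanal; 2 but-3-en-2-one
Product: 3 (S)-2-methyl-5-oxohexanal
Conditions: (R)-2-[methoxy(diphenyl)methyl]pyrrolidine (5 mol %), ethyl 3,4-dihydroxybenzoate (20 mol %), neat, 4 °C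
Reagents that add atoms: none
Why: Enamine-catalysed Michael addition in which the (R)-diarylprolinol ether forms an E-enamine of propanal with one face shielded by the diphenyl(methoxy)methyl group, so that the vinyl ketone is attacked from the open face and the α-stereocentre should be set as S under catalyst control.

Step 2
Reactants: 3 (S)-2-methyl-5-oxohexanal
Product: 5 (S)-4-methylcyclohex-2-en-1-one, via ketol 4 (not isolated)
Conditions: KOH (0.1 M aq.), n-Bu4NOH (cat.), Et2O–THF, reflux
Reagents that add atoms: none
Why: Intramolecular aldol condensation (methyl-ketone enolate onto the aldehyde, 6-enolexo-exo-trig, then E1cB dehydration) closes ring B, and the stereocentre, now γ to the carbonyl, should be kept because ring closure under dilute hydroxide is expected to outpace enolisation of the aldehyde.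

Step 3
Reactants: 5 (S)-4-methylcyclohex-2-en-1-one
Product: 6 trimethyl{[(3R,4S)-3,4-dimethylcyclohex-1-en-1-yl]oxy}silane
Conditions: Me2CuLi (from CuI and 2 MeLi), Me3SiCl, Et2O, −78 → −20 °C; Et3N, pentane work-up
Reagents that add atoms: lithium dimethylcuprate, [Li+].C[Cu-]C; chlorotrimethylsilane, C[Si](C)(C)Cl
Why: Chlorosilane-assisted cuprate conjugate addition delivers the methyl group anti to the C4 methyl (mainly the 3,4-trans isomer is expected) and fixes the enolate as its silyl ether, and the new C3 centre is of no consequence because it becomes sp2 in step 4.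

Step 4
Reactants: 6 trimethyl{[(3R,4S)-3,4-dimethylcyclohex-1-en-1-yl]oxy}silane
Product: 7 (S)-3,4-dimethylcyclohex-2-en-1-one
Conditions: Pd(OAc)2 (10 mol %), O2 (1 atm), DMSO, 25 °C
Reagents that add atoms: none
Why: Saegusa–Ito oxidation in which divalent palladium binds the enolate at C2 and β-hydride elimination can only take the C3–H, so the alkene returns between C2 and C3 with the new methyl on C3 while the C4 stereocentre is untouched and O2 reoxidises zerovalent palladium.

Step 5
Reactants: 8 1,2,4,5-tetramethoxybenzene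
Product: 10 (2,3,5,6-tetramethoxyphenyl)methanol, via aryllithium 9 (not isolated)
Conditions: n-BuLi, THF, 0 → 25 °C; (CH2O)n, 0 → 25 °C; H2O
Reagents that add atoms: paraformaldehyde (as formaldehyde), C=O
Why: Directed ortho-metalation at the position flanked by two methoxy groups followed by hydroxymethylation is preferred to direct chloromethylation, which on an arene with two equivalent activated positions tends to over-react and to form diarylmethanes.

Step 6
Reactants: 10 (2,3,5,6-tetramethoxyphenyl)methanol
Product: 11 3-(chloromethyl)-1,2,4,5-tetramethoxybenzene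
Conditions: SOCl2, pyridine, CH2Cl2, 0 °C
Reagents that add atoms: thionyl chloride, ClS(Cl)=O
Why: Chlorodehydroxylation of an electron-rich benzylic alcohol through its chlorosulfite, with pyridine taking up HCl so that the labile chloride, used freshly, is not exposed to acid.

Step 7
Reactants: 11 3-(chloromethyl)-1,2,4,5-tetramethoxybenzene
Product: 12 [(2,3,5,6-tetramethoxyphenyl)methyl]magnesium chloride
Conditions: Mg turnings, 2-methyltetrahydrofuran, 0 °C, slow addition; titrated solution used directly
Reagents that add atoms: magnesium, [Mg]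
Why: Insertion of magnesium into the benzylic C–Cl bond (Grignard formation), in which the chloride, the low temperature and the slow addition are chosen to hold back Wurtz homocoupling and both ortho positions are blocked so that the reagent can react only at the benzylic carbon.

Step 8
Reactants: 7 (S)-3,4-dimethylcyclohex-2-en-1-one; 12 [(2,3,5,6-tetramethoxyphenyl)methyl]magnesium chloride; 13 3-(trimethylsilyl)but-3-en-2-one
Product: 17 (2S,3R,4S)-3,4-dimethyl-2-(3-oxobutyl)-3-[(2,3,5,6-tetramethoxyphenyl)methyl]cyclohexan-1-one, via silyl enol ether 14 (not isolated), via lithium enolate 15 (not isolated), via α-silyl diketone 16 (not isolated)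
Conditions: 12 (1.5 equiv, slow addition), CuBr·SMe2 (20 mol %), Me3SiCl (2 equiv), THF, −78 → −40 °C; evaporation, pentane, filtration under Ar; MeLi (1.05 equiv), THF, 0 → 25 °C; 13 (1.2 equiv), −78 → −30 °C; MeOH, KF, 25 °C
Reagents that add atoms: none
Why: Monovalent copper converts Grignard reagent 12 into a benzylcopper species that adds 1,4 to enone 7 under activation by Me3SiCl, which silylates the enolate as it forms (C9–C11, silyl enol ether 14); MeLi then cleaves the O–Si bond to the regiodefined C5–C10 lithium enolate 15, which adds as a Michael donor to the α-silyl vinyl ketone 13 (C10–C1), the silyl group stabilising the adduct carbanion and holding back polymerisation and proton transfer, and fluoride in methanol finally removes that silyl group. The closest known reaction type is the chlorosilane-accelerated copper-catalysed conjugate addition of Grignard reagents to 3-substituted cyclohexenones, joined to the α-silyl vinyl ketone form of the Robinson annulation on an enolate released from its silyl enol ether. No ring is closed. C9: allylic strain with the C9 methyl holds the C8 methyl pseudoaxial in the enone and the benzyl group enters axially on the opposite face, so that benzyl is trans to the C8 methyl and the two methyl groups are cis. C10: the acceptor approaches the enolate anti to the then axial benzyl arm, and since C10 stays epimerisable α to the C5 ketone the methanolic fluoride treatment lets it settle with the side chain equatorial and trans to the benzyl arm. The step needs 1,4- over 1,2-addition, secured by copper together with Me3SiCl at low temperature, and bond formation at C10 and not at C6, secured because the enolate stems from the conjugate addition and not from deprotonation.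

Step 9
Reactants: 17 (2S,3R,4S)-3,4-dimethyl-2-(3-oxobutyl)-3-[(2,3,5,6-tetramethoxyphenyl)methyl]cyclohexan-1-one
Product: 19 (4aR,5R,6S)-5,6-dimethyl-5-[(2,3,5,6-tetramethoxyphenyl)methyl]-4,4a,5,6,7,8-hexahydronaphthalen-2(3H)-one, via ketol 18 (not isolated)
Conditions: NaOMe, MeOH, 65 °C
Reagents that add atoms: none
Why: Intramolecular aldol condensation (second stage of a Robinson annulation, 6-enolexo-exo-trig, E1cB dehydration) of the methyl-ketone enolate onto the C5 ketone closes ring A as the Δ4-3-ketone, and C10, α to the C5 carbonyl until closure, is expected to stay in its more stable configuration with C1 trans to the benzyl arm.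

Step 10
Reactants: 19 (4aR,5R,6S)-5,6-dimethyl-5-[(2,3,5,6-tetramethoxyphenyl)methyl]-4,4a,5,6,7,8-hexahydronaphthalen-2(3H)-one
Product: 21 (4aS,5R,6S)-1,1,5,6-tetramethyl-5-[(2,3,5,6-tetramethoxyphenyl)methyl]-3,4,4a,5,6,7-hexahydronaphthalen-2(1H)-one, via monomethyl ketone 20 (not isolated)
Conditions: KOt-Bu (2.5 equiv), t-BuOH–THF, 25 °C; MeI (5 equiv), 25 → 40 °C
Reagents that add atoms: iodomethane, CI
Why: Deconjugative α,α-dimethylation of a Δ4-3-ketone: the extended dienolate formed by removal of a C6–H is methylated twice at C4, which locks the alkene at C5=C6; the secondary C6–H is expected to be removed in preference to the tertiary C10–H next to quaternary C9, so that C10 keeps its configuration.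

Step 11
Reactants: 21 (4aS,5R,6S)-1,1,5,6-tetramethyl-5-[(2,3,5,6-tetramethoxyphenyl)methyl]-3,4,4a,5,6,7-hexahydronaphthalen-2(1H)-one
Product: 23 1,2,4,5-tetramethoxy-3-{[(1R,2S,8aS)-1,2,5,5-tetramethyl-1,2,3,5,6,7,8,8a-octahydronaphthalen-1-yl]methyl}benzene, via hydrazone 22 (not isolated)
Conditions: N2H4·H2O, KOH, diethylene glycol, 130 → 205 °C
Reagents that add atoms: none
Why: Wolff–Kishner reduction under Huang-Minlon conditions, in which the hindered C3 ketone forms its hydrazone and loses N2 at high temperature, while the alkene cannot move into conjugation because C4 is quaternary and the electron-rich aryl methyl ethers should survive.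

Step 12
Reactants: 23 1,2,4,5-tetramethoxy-3-{[(1R,2S,8aS)-1,2,5,5-tetramethyl-1,2,3,5,6,7,8,8a-octahydronaphthalen-1-yl]methyl}benzene
Product: 24 2,5-dimethoxy-3-{[(1R,2S,8aS)-1,2,5,5-tetramethyl-1,2,3,5,6,7,8,8a-octahydronaphthalen-1-yl]methyl}cyclohexa-2,5-diene-1,4-dione
Conditions: (NH4)2Ce(NO3)6 (2.5 equiv), MeCN–H2O, 0 °C
Reagents that add atoms: water, O
Why: Oxidative demethylation by tetravalent cerium (two one-electron oxidations, ipso attack of water, loss of methanol) gives the para-quinone, and because the arene is symmetric about the C11–aryl axis either para pair of methoxy groups leads to the same 2,5-dimethoxy-3-alkylquinone while the isolated alkene should stay untouched at 0 °C.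

Step 13
Reactants: 24 2,5-dimethoxy-3-{[(1R,2S,8aS)-1,2,5,5-tetramethyl-1,2,3,5,6,7,8,8a-octahydronaphthalen-1-yl]methyl}cyclohexa-2,5-diene-1,4-dione
Product: 26 2-hydroxy-5-methoxy-3-{[(1R,2S,8aS)-1,2,5,5-tetramethyl-1,2,3,5,6,7,8,8a-octahydronaphthalen-1-yl]methyl}cyclohexa-2,5-diene-1,4-dione (CNP0348245.1), via potassium salt 25 (not isolated)
Conditions: KOH (2 M aq.), MeOH, 25 °C; then HCl (1 M aq.)
Reagents that add atoms: potassium hydroxide, [K+].[OH-]
Why: Vinylogous ester hydrolysis by addition–elimination, expected at the methoxy group next to the bulky alkyl arm because that group is twisted out of conjugation and its carbon is the more electrophilic one, after which the vinylogous carboxylate anion resists further attack until it is protonated in the acid work-up.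

**Compound list**
1 | propanal | CCC=O | starting material
2 | but-3-en-2-one | CC(=O)C=C | starting material
3 | (S)-2-methyl-5-oxohexanal | CC(=O)CC[C@H](C)C=O | intermediate
4 | (4S)-3-hydroxy-4-methylcyclohexan-1-one (ketol, either configuration at C3) | OC1CC(=O)CC[C@@H]1C | intermediate
5 | (S)-4-methylcyclohex-2-en-1-one | C1=CC(=O)CC[C@@H]1C | intermediate
6 | trimethyl{[(3R,4S)-3,4-dimethylcyclohex-1-en-1-yl]oxy}silane | C[Si](C)(C)OC1=C[C@H](C)[C@@H](C)CC1 | intermediate
7 | (S)-3,4-dimethylcyclohex-2-en-1-one | CC1=CC(=O)CC[C@@H]1C | intermediate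
8 | 1,2,4,5-tetramethoxybenzene | COc1cc(OC)c(OC)cc1OC | starting material
9 | (2,3,5,6-tetramethoxyphenyl)lithium | COc1cc(OC)c(OC)c([Li])c1OC | intermediate
10 | (2,3,5,6-tetramethoxyphenyl)methanol | COc1cc(OC)c(OC)c(CO)c1OC | intermediate
11 | 3-(chloromethyl)-1,2,4,5-tetramethoxybenzene | COc1cc(OC)c(OC)c(CCl)c1OC | intermediate
12 | [(2,3,5,6-tetramethoxyphenyl)methyl]magnesium chloride | COc1cc(OC)c(OC)c(C[Mg]Cl)c1OC | intermediate
13 | 3-(trimethylsilyl)but-3-en-2-one | CC(=O)C(=C)[Si](C)(C)C | starting material
14 | {[(3R,4S)-3,4-dimethyl-3-[(2,3,5,6-tetramethoxyphenyl)methyl]cyclohex-1-en-1-yl]oxy}trimethylsilane (benzyl trans to the C8 methyl) | COc1cc(OC)c(OC)c(C[C@@]2(C)C=C(O[Si](C)(C)C)CC[C@@H]2C)c1OC | intermediate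
15 | lithium (3R,4S)-3,4-dimethyl-3-[(2,3,5,6-tetramethoxyphenyl)methyl]cyclohex-1-en-1-olate | COc1cc(OC)c(OC)c(C[C@@]2(C)C=C(O[Li])CC[C@@H]2C)c1OC | intermediate
16 | (2S,3R,4S)-3,4-dimethyl-2-[3-oxo-2-(trimethylsilyl)butyl]-3-[(2,3,5,6-tetramethoxyphenyl)methyl]cyclohexan-1-one (either configuration at the silyl-bearing carbon) | COc1cc(OC)c(OC)c(C[C@@]2(C)[C@H](CC(C(C)=O)[Si](C)(C)C)C(=O)CC[C@@H]2C)c1OC | intermediate
17 | (2S,3R,4S)-3,4-dimethyl-2-(3-oxobutyl)-3-[(2,3,5,6-tetramethoxyphenyl)methyl]cyclohexan-1-one | COc1cc(OC)c(OC)c(C[C@@]2(C)[C@H](CCC(C)=O)C(=O)CC[C@@H]2C)c1OC | intermediate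
18 | (4aS,5R,6S)-8a-hydroxy-5,6-dimethyl-5-[(2,3,5,6-tetramethoxyphenyl)methyl]octahydronaphthalen-2(1H)-one (ketol, either configuration at C8a) | COc1cc(OC)c(OC)c(C[C@@]2(C)[C@@H]3CCC(=O)CC3(O)CC[C@@H]2C)c1OC | intermediate
19 | (4aR,5R,6S)-5,6-dimethyl-5-[(2,3,5,6-tetramethoxyphenyl)methyl]-4,4a,5,6,7,8-hexahydronaphthalen-2(3H)-one | COc1cc(OC)c(OC)c(C[C@@]2(C)[C@@H]3CCC(=O)C=C3CC[C@@H]2C)c1OC | intermediate
20 | (4aS,5R,6S)-1,5,6-trimethyl-5-[(2,3,5,6-tetramethoxyphenyl)methyl]-3,4,4a,5,6,7-hexahydronaphthalen-2(1H)-one (either configuration at C1) | COc1cc(OC)c(OC)c(C[C@@]2(C)[C@@H]3CCC(=O)C(C)C3=CC[C@@H]2C)c1OC | intermediate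
21 | (4aS,5R,6S)-1,1,5,6-tetramethyl-5-[(2,3,5,6-tetramethoxyphenyl)methyl]-3,4,4a,5,6,7-hexahydronaphthalen-2(1H)-one | COc1cc(OC)c(OC)c(C[C@@]2(C)[C@@H]3CCC(=O)C(C)(C)C3=CC[C@@H]2C)c1OC | intermediate
22 | hydrazone of 21 at the ring-A carbonyl | COc1cc(OC)c(OC)c(C[C@@]2(C)[C@@H]3CCC(=NN)C(C)(C)C3=CC[C@@H]2C)c1OC | intermediate
23 | 1,2,4,5-tetramethoxy-3-{[(1R,2S,8aS)-1,2,5,5-tetramethyl-1,2,3,5,6,7,8,8a-octahydronaphthalen-1-yl]methyl}benzene | COc1cc(OC)c(OC)c(C[C@@]2(C)[C@@H]3CCCC(C)(C)C3=CC[C@@H]2C)c1OC | intermediate
24 | 2,5-dimethoxy-3-{[(1R,2S,8aS)-1,2,5,5-tetramethyl-1,2,3,5,6,7,8,8a-octahydronaphthalen-1-yl]methyl}cyclohexa-2,5-diene-1,4-dione | COC1=CC(=O)C(OC)=C(C[C@@]2(C)[C@@H]3CCCC(C)(C)C3=CC[C@@H]2C)C1=O | intermediate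
25 | potassium salt of 26 (vinylogous carboxylate) | COC1=CC(=O)C([O-])=C(C[C@@]2(C)[C@@H]3CCCC(C)(C)C3=CC[C@@H]2C)C1=O.[K+] | intermediate
26 | 2-hydroxy-5-methoxy-3-{[(1R,2S,8aS)-1,2,5,5-tetramethyl-1,2,3,5,6,7,8,8a-octahydronaphthalen-1-yl]methyl}cyclohexa-2,5-diene-1,4-dione | COC1=CC(=O)C(O)=C(C[C@@]2(C)[C@@H]3CCCC(C)(C)C3=CC[C@@H]2C)C1=O | target

**Step count**
Total: 13 steps. Longest linear sequence: 10 steps (steps 1–4 and 8–13); the arene branch (steps 5–7) joins at step 8.

**Steps most likely to fail**

Step 8 (key step). Transfer of the doubly ortho-substituted benzyl group from copper to the β,β-disubstituted enone may be outrun by 1,2-addition and by Wurtz-type homocoupling of the organometallic, so that C9–C11 does not form. The fallback sets out from 7 and comes back at 19: the C9 substituent is brought in as a vinyl group and the arene is attached to C11 afterwards with reversed polarity.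
- Vinylmagnesium bromide with CuBr·SMe2 and Me3SiCl should add to 7 anti to the C8 methyl and give the vinyl silyl enol ether F1.
- Mukaiyama–Michael addition of F1 to but-3-en-2-one 2 (TiCl4, CH2Cl2, −78 °C) gives the vinyl diketone F2.
- NaOMe in MeOH closes ring A through the ketol F3 to the vinyl octalone F4.
- Ozonolysis (O3, CH2Cl2–MeOH, −78 °C; then Me2S), stopped at the first excess of ozone, should cleave the isolated vinyl group ahead of the electron-poor enone alkene and give the C11 aldehyde F5.
- Aryllithium 9 (one equivalent, THF, −78 °C) should add to the aldehyde ahead of the conjugated ketone and give the benzylic carbinol F6.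
- Ionic deoxygenation (Et3SiH, CF3CO2H, CH2Cl2, 0 °C) through the strongly stabilised benzylic cation then gives 19.

Step 10. Removal of the tertiary C10–H instead of a C6–H during dienolate formation would put the alkene at C5=C10 and erase the C10 stereocentre; O-methylation and methylation at C2 are further drains. The fallback sets out from 19 and comes back at 21 by way of 20: the position of the diene is fixed in an isolable derivative before any C–C bond is made.
- Isopropenyl acetate with TsOH (cat.) at reflux, under equilibrating conditions, should give the heteroannular dienyl acetate F7, which is purified.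
- MeLi (2 equiv, 1,2-dimethoxyethane, 0 °C) cleaves the acetate to the lithium dienolate F8 with both double bonds already in place.
- MeI gives the 4-methyl ketone 20.
- NaH and MeI in THF remove the C4–H of 20, which is both α to the ketone and allylic, and give 21.

Step 13. Hydroxide may discriminate poorly between the two vinylogous ester positions, or hydrolysis may run on past the mono-hydroxy stage. The fallback sets out from 24 and comes back at 26: differentiation is moved from the hydrolysis to a reversible etherification.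
- Excess KOH in aqueous dioxane at 80 °C drives hydrolysis to the dipotassium salt F9, and HCl releases the 2,5-dihydroxyquinone F10.
- Acid-catalysed vinylogous esterification (MeOH, TsOH cat., 25 °C) should etherify the hydroxyl flanked by the ring C–H and not the one next to the alkyl arm, which gives 26.

**Further compounds**
F1 | step 8 | {[(3R,4S)-3-ethenyl-3,4-dimethylcyclohex-1-en-1-yl]oxy}trimethylsilane | C=C[C@@]1(C)C=C(O[Si](C)(C)C)CC[C@@H]1C
F2 | step 8 | (2S,3R,4S)-3-ethenyl-3,4-dimethyl-2-(3-oxobutyl)cyclohexan-1-one | C=C[C@@]1(C)[C@H](CCC(C)=O)C(=O)CC[C@@H]1C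
F3 | step 8 | 5-ethenyl-8a-hydroxy-5,6-dimethyloctahydronaphthalen-2(1H)-one (ketol, other centres as in F2, either configuration at C8a) | C=C[C@@]1(C)[C@@H]2CCC(=O)CC2(O)CC[C@@H]1C
F4 | step 8 | (4aR,5R,6S)-5-ethenyl-5,6-dimethyl-4,4a,5,6,7,8-hexahydronaphthalen-2(3H)-one | C=C[C@@]1(C)[C@@H]2CCC(=O)C=C2CC[C@@H]1C
F5 | step 8 | 1,2-dimethyl-6-oxo-1,2,3,4,6,7,8,8a-octahydronaphthalene-1-carbaldehyde (C11 aldehyde, ring configuration as in 19) | O=C[C@@]1(C)[C@@H]2CCC(=O)C=C2CC[C@@H]1C
F6 | step 8 | 5-[hydroxy(2,3,5,6-tetramethoxyphenyl)methyl]-5,6-dimethyl-4,4a,5,6,7,8-hexahydronaphthalen-2(3H)-one (ring configuration as in 19, carbinol carbon either way) | COc1cc(OC)c(OC)c(C(O)[C@@]2(C)[C@@H]3CCC(=O)C=C3CC[C@@H]2C)c1OC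
F7 | step 10 | 5,6-dimethyl-5-[(2,3,5,6-tetramethoxyphenyl)methyl]-3,4,4a,5,6,7-hexahydronaphthalen-2-yl acetate (dienyl acetate, configuration as in 19) | COc1cc(OC)c(OC)c(C[C@@]2(C)[C@@H]3CCC(OC(C)=O)=CC3=CC[C@@H]2C)c1OC
F8 | step 10 | lithium 5,6-dimethyl-5-[(2,3,5,6-tetramethoxyphenyl)methyl]-3,4,4a,5,6,7-hexahydronaphthalen-2-olate (dienolate, configuration as in 19) | COc1cc(OC)c(OC)c(C[C@@]2(C)[C@@H]3CCC(O[Li])=CC3=CC[C@@H]2C)c1OC
F9 | step 13 | dipotassium salt of F10 | [K+].[K+].[O-]C1=CC(=O)C([O-])=C(C[C@@]2(C)[C@@H]3CCCC(C)(C)C3=CC[C@@H]2C)C1=O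
F10 | step 13 | 2,5-dihydroxy-3-{[(1R,2S,8aS)-1,2,5,5-tetramethyl-1,2,3,5,6,7,8,8a-octahydronaphthalen-1-yl]methyl}cyclohexa-2,5-diene-1,4-dione | OC1=CC(=O)C(O)=C(C[C@@]2(C)[C@@H]3CCCC(C)(C)C3=CC[C@@H]2C)C1=O
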